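Midnight and the north-east run hold the same loading of free catalyst, 10 mol%, for the same 15 min. Midnight has 1.20 equiv of coupling partner against 2.4 equiv, though, and stands at 0 °C against −5 °C. North-east ends at 21 % target, and the two differences have to be weighed to place midnight.

| flask | substrate | coupling partner | free catalyst | temperature | remark | time |
|---|---|---|---|---|---|---|
| south-east | 0.10 M | 1.2 equiv | 5 mol% | −5 °C | run made earlier |  |
| north-west | 0.10 M | 1.2 equiv | 7.5 mol% | 25 °C | run made earlier |  |
| north-east | 0.10 M | 2.4 equiv | 10 mol% | −5 °C | run made earlier |  |
| midnight | 0.10 M | 1.20 equiv | 10 mol% | 0 °C |  | 15 min |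
| dusk | 0.10 M | 1.20 equiv | 10 mol% | 50 °C |  | 15 min |
| summer | 0.10 M | 1.20 equiv | 10 mol% | 25 °C |  | 15 min |

| run | time / min | target / % | substrate / % |
|---|---|---|---|
| south-east | 2.00 | 0 | 95 |
| south-east | 4.00 | 6 | 94 |
| south-east | 6.00 | 5 | 90 |
| south-east | 8.00 | 3 | 90 |
| south-east | 10.0 | 7 | 90 |
| south-east | 12.0 | 10 | 85 |
| south-east | 15.0 | 11 | 87 |
| north-west | 0.667 | 12 | 85 |
| north-west | 1.33 | 22 | 75 |
| north-west | 2.00 | 30 | 61 |
| north-west | 2.50 | 39 | 56 |
| north-west | 3.00 | 46 | 51 |
| north-west | 4.00 | 54 | 38 |
| north-east | 1.33 | 1 | 88 |
| north-east | 4.00 | 8 | 85 |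
| north-east | 8.00 | 11 | 81 |
| north-east | 10.0 | 18 | 77 |
| north-east | 15.0 | 21 | 73 |

(readings scatter by 2 percentage points)

- the analysis behind the earlier runs scatters by 2 percentage points, standard deviation
- what may be going on: substrate <-> dormant form; coupling partner + free catalyst <-> catalyst intermediate A; catalyst intermediate B -> free catalyst + target; target -> over-reaction product; substrate + catalyst intermediate A <-> catalyst intermediate B

- the flask with the highest amount of target, in percent of the substrate charged ("all alike" if they lie within 1.5 percentage points) (midnight / dusk / summer / all alike)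
- final target, as a percentage of the substrate charged, in midnight
- final target, as a percentage of the substrate charged, in dusk
- final target, as a percentage of the substrate charged, in summer

At the first reading, substrate and target together fall short of the charge by 5.00 % in south-east and 11.0 % in north-east, close to their loadings of 5 mol% and 10 mol%. The catalyst therefore appears to sit on substrate as catalyst intermediate B, the resting state, and the amount of this bound catalyst, not the substrate left, appears to set the rate. North-east then reads a turnover of 0.140 min⁻¹, the fraction of the charge made into target per minute per fraction of catalyst charged. South-east, with less catalyst and less coupling partner, reads 0.147 min⁻¹, so the extra coupling partner of north-east shows nothing within the scatter. Midnight differs from north-east, then, by its temperature.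

North-west, at 25 °C, reads 1.80 min⁻¹. Taking the same factor for each degree between the two temperatures:

turnover in midnight = 0.214 min⁻¹

target in midnight = turnover × loading × time = 32.1 %

The same turnover gives the time to use up the charge, 1/(turnover × loading):

midnight: 46.7 min, longer than the 15 min given

summer: 5.56 min, shorter than the 15 min given

Midnight thus stays on its straight line and ends above north-east. Summer should come close to the charge, minus what stands as dormant form at the end and whatever target goes on to over-reaction product. Dusk, hotter still, should lose more to over-reaction product, so summer is put highest here.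

The forecast gives 35 % for midnight against the 32.1 % here, 65 % for dusk and 89 % for summer, with summer highest, and says of dusk: “Over-reaction is poorly constrained”.

The flasks give 36.9 % in midnight, 77.5 % in dusk and 94.1 % in summer, so summer stands highest.

    substrate ⇌ dormant form (K = 1.48, k = 2.77 × 10⁻⁴ s⁻¹, Ea = 94.0 kJ mol⁻¹, ΔH = −13.0 kJ mol⁻¹)
    coupling partner + free catalyst ⇌ catalyst intermediate A (K = 315 M⁻¹, k = 22.2 M⁻¹ s⁻¹, Ea = 40.0 kJ mol⁻¹, ΔH = 5.00 kJ mol⁻¹)
    catalyst intermediate B → free catalyst + target (k = 0.107 s⁻¹, Ea = 78.0 kJ mol⁻¹)
    target → over-reaction product (k = 9.91 × 10⁻⁶ s⁻¹, Ea = 110 kJ mol⁻¹)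
    substrate + catalyst intermediate A ⇌ catalyst intermediate B (K = 6.88 M⁻¹, k = 27.8 M⁻¹ s⁻¹, Ea = 53.0 kJ mol⁻¹, ΔH = −43.0 kJ mol⁻¹)
    (constants at 25 °C)

Midnight's own turnover comes to 0.246 min⁻¹, against 0.140 min⁻¹ in north-east and 0.214 min⁻¹ reckoned here. Midnight still holds 56.3 % of its substrate at 15.0 min, and two things, each a part of it, act together to keep its target at 36.9 %: ten times the time gives 98.8 %, and the same flask without the return of catalyst intermediate B to substrate and catalyst intermediate A gives 51.7 %. In summer, the north-west turnover has the charge used up after 5.56 min, but at 7.50 min that flask holds 86.2 % target and still 8.53 % substrate.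

(The numbers in the tables were computed for substances that don't exist, and the scatter is random.)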